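**Retrosynthetic overview**
1. Target 29 ⇒ 28: the 7α-OH comes last, by SeO2 allylic hydroxylation of the 8(17)-ene.
2. 28 ⇒ acyclic epoxy triene 26 in one Ti(III) radical cascade: ring A first (C4–C5), then ring B (C9–C10), then the exocyclic alkene. 26 already carries the angelate, the acetate and the C13 vinyl carbinol, and its C2 ester is asked to force the 3α (axial) C–O fold.
3. 26 ⇒ triol 23 (selective acetylation, Mitsunobu inversion with angelic acid) ⇒ ketone 9 + phosphonium salt 20 (Z-selective Still–Wittig for C5=C10).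
4. 9 ⇒ hydroxyacetone + prenal (catalytic asymmetric aldol, A(1,3)-controlled epoxidation).
5. 20 ⇒ 5-chloropent-1-yne (Negishi carboalumination) + (S)-2-methylglycidol (two sulfonium-ylide homologations, B-alkyl Suzuki).

Assumption: labdane numbering (C1–C20, C20 = the CH2O group on C10) is used for the target and its acyclic precursors, α = the face opposite C20, and the (S,S)-bisphosphoramide is taken as the catalyst antipode that gives Si-face aldol addition.

**Route**

Step 1
Reactants: 1 hydroxyacetone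
Product: 2 1-[(tert-butyldimethylsilyl)oxy]propan-2-one
Conditions: TBSCl, imidazole, CH2Cl2, 0 °C to rt
Reagents that add atoms: tert-butyldimethylsilyl chloride, CC(C)(C)[Si](C)(C)Cl
Why: Standard silylation; the bulky, non-chelating silyl ether later steers enolisation to the methyl group and provides the α-alkoxy ketone needed for the Z-selective Wittig reaction.

Step 2
Reactants: 2 1-[(tert-butyldimethylsilyl)oxy]propan-2-one
Product: 4 tert-butyldimethyl{[2-(trimethylsilyloxy)prop-2-en-1-yl]oxy}silane, via lithium enolate 3 (not isolated)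
Conditions: LDA, THF, −78 °C; TMSCl, −78 to 0 °C
Reagents that add atoms: chlorotrimethylsilane, C[Si](C)(C)Cl
Why: Kinetic deprotonation at the unhindered methyl group (the CH2 next to the bulky OTBS is shielded) and O-silylation give the terminal silyl enol ether.

Step 3
Reactants: 4 tert-butyldimethyl{[2-(trimethylsilyloxy)prop-2-en-1-yl]oxy}silane; 5 3-methylbut-2-enal (prenal)
Product: 7 (S)-1-[(tert-butyldimethylsilyl)oxy]-4-hydroxy-6-methylhept-5-en-2-one, via trichlorosilyl aldolate 6 (not isolated)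
Conditions: SiCl4, (S,S)-Denmark bisphosphoramide (5 mol%), i-Pr2NEt (10 mol%), CH2Cl2, −78 °C; aq. NaHCO3
Reagents that add atoms: none
Why: Denmark's Lewis-base-activated SiCl4 Mukaiyama aldol of a methyl-ketone enol silane with a conjugated aldehyde; catalyst-controlled Si-face addition sets the carbinol (future C2) as S, opposite to the target, because step 13 inverts it.

Step 4
Reactants: 7 (S)-1-[(tert-butyldimethylsilyl)oxy]-4-hydroxy-6-methylhept-5-en-2-one
Product: 8 (4S)-1-[(tert-butyldimethylsilyl)oxy]-4-[(2R)-3,3-dimethyloxiran-2-yl]-4-hydroxybutan-2-one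
Conditions: mCPBA, NaHCO3, CH2Cl2, 0 °C
Reagents that add atoms: meta-chloroperoxybenzoic acid, OOC(=O)c1cccc(Cl)c1
Why: Henbest hydroxyl-directed epoxidation of the only alkene; A(1,3) strain with the cis-methyl holds the carbinol H in the alkene plane, so the hydrogen-bonded peracid adds to one face and gives the threo epoxy alcohol (about 95:5), setting C3.

Step 5
Reactants: 8 (4S)-1-[(tert-butyldimethylsilyl)oxy]-4-[(2R)-3,3-dimethyloxiran-2-yl]-4-hydroxybutan-2-one
Product: 9 (4S)-1,4-bis[(tert-butyldimethylsilyl)oxy]-4-[(2R)-3,3-dimethyloxiran-2-yl]butan-2-one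
Conditions: TBSCl, imidazole, DMAP (cat.), DMF, rt
Reagents that add atoms: tert-butyldimethylsilyl chloride, CC(C)(C)[Si](C)(C)Cl
Why: Silylation of the secondary alcohol blocks retro-aldol and E1cB loss of the β-oxygen under the basic Wittig conditions; the epoxide and ketone tolerate imidazole/DMF.

Step 6
Reactants: 10 (S)-2-methylglycidol
Product: 11 (R)-2-methylbut-3-ene-1,2-diol
Conditions: Me3S+ I−, n-BuLi, THF, −10 °C to rt
Reagents that add atoms: trimethylsulfonium iodide, C[S+](C)C.[I-]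
Why: Dimethylsulfonium methylide opens the epoxide at CH2 and a second ylide equivalent eliminates Me2S (epoxide to one-carbon-homologated allylic alcohol); no bond to the quaternary stereocentre is broken, so its configuration is carried over (only the CIP descriptor changes).

Step 7
Reactants: 12 5-chloropent-1-yne
Product: 14 (E)-5-chloro-1-iodo-2-methylpent-1-ene, via alkenylalane 13 (not isolated)
Conditions: Me3Al, Cp2ZrCl2 (25 mol%), CH2Cl2, 0 °C to rt; I2, THF, −30 to 0 °C
Reagents that add atoms: trimethylaluminium, C[Al](C)C; iodine, II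
Why: Negishi Zr-catalysed syn-carboalumination puts methyl on the internal and Al on the terminal carbon, and iodinolysis with retention gives the E-trisubstituted vinyl iodide (future C8=C9); the alkyl chloride is inert.

Step 8
Reactants: 11 (R)-2-methylbut-3-ene-1,2-diol; 14 (E)-5-chloro-1-iodo-2-methylpent-1-ene
Product: 16 (2R,5E)-9-chloro-2,6-dimethylnon-5-ene-1,2-diol, via B-alkyl borane 15 (not isolated)
Conditions: 9-BBN (3.3 equiv), THF, 0 °C to rt; then 14, Pd(dppf)Cl2 (5 mol%), AsPh3, 3 M aq. NaOH, DMF, rt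
Reagents that add atoms: none
Why: Anti-Markovnikov hydroboration of the vinyl group (two further borane equivalents cap the hydroxyls) and B-alkyl Suzuki–Miyaura coupling form C9–C11 with retention of the E-alkene; the C13 centre is not involved.

Step 9
Reactants: 16 (2R,5E)-9-chloro-2,6-dimethylnon-5-ene-1,2-diol
Product: 18 (3R,6E)-10-chloro-3,7-dimethyldeca-1,6-dien-3-ol, via epoxide 17 (not isolated)
Conditions: NaH, N-tosylimidazole, THF, 0 °C to rt; then preformed Me3S+ I−/n-BuLi, −10 °C to rt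
Reagents that add atoms: trimethylsulfonium iodide, C[S+](C)C.[I-]
Why: Selective primary tosylation and Williamson closure give the 2,2-disubstituted epoxide, and the same sulfonium-ylide homologation as in step 6 turns it into the tertiary vinyl carbinol with C13 (R) untouched.

Step 10
Reactants: 18 (3R,6E)-10-chloro-3,7-dimethyldeca-1,6-dien-3-ol
Product: 20 [(4E,8R)-8-hydroxy-4,8-dimethyldeca-4,9-dien-1-yl]triphenylphosphonium iodide, via alkyl iodide 19 (not isolated)
Conditions: NaI, PPh3, NaHCO3 (cat.), MeCN, reflux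
Reagents that add atoms: sodium iodide, [Na+].[I-]; triphenylphosphine, c1ccc(cc1)P(c1ccccc1)c1ccccc1
Why: Finkelstein exchange followed by SN2 quaternisation of the primary halide; the tertiary allylic alcohol is inert under these neutral conditions.

Step 11
Reactants: 9 (4S)-1,4-bis[(tert-butyldimethylsilyl)oxy]-4-[(2R)-3,3-dimethyloxiran-2-yl]butan-2-one; 20 [(4E,8R)-8-hydroxy-4,8-dimethyldeca-4,9-dien-1-yl]triphenylphosphonium iodide
Product: 23 (3R,6E,10Z,13S)-13-[(2R)-3,3-dimethyloxiran-2-yl]-11-(hydroxymethyl)-3,7-dimethyltrideca-1,6,10-triene-3,13-diol, via alkoxide ylide 21 (not isolated), via bis-silyl triene 22 (not isolated)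
Conditions: 20, KHMDS (2 equiv), THF, −78 to 0 °C; 9, −78 °C to rt; then TBAF/AcOH, rt
Reagents that add atoms: none
Why: Still's Z-selective Wittig reaction of an α-silyloxy ketone with an unstabilised ylide places CH2OSi (C20) cis to the ylide chain (C6), fixing the C5=C10 geometry needed for the trans-decalin; buffered fluoride then removes both TBS groups without Payne scrambling.

Step 12
Reactants: 23 (3R,6E,10Z,13S)-13-[(2R)-3,3-dimethyloxiran-2-yl]-11-(hydroxymethyl)-3,7-dimethyltrideca-1,6,10-triene-3,13-diol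
Product: 24 (3R,6E,10Z,13S)-11-(acetoxymethyl)-13-[(2R)-3,3-dimethyloxiran-2-yl]-3,7-dimethyltrideca-1,6,10-triene-3,13-diol
Conditions: AcCl (1.05 equiv), 2,4,6-collidine, CH2Cl2, −78 °C
Reagents that add atoms: acetyl chloride, CC(=O)Cl
Why: Kinetically selective acylation of the primary allylic alcohol (C20) over the hindered α-epoxy secondary alcohol and the tertiary alcohol.

Step 13
Reactants: 24 (3R,6E,10Z,13S)-11-(acetoxymethyl)-13-[(2R)-3,3-dimethyloxiran-2-yl]-3,7-dimethyltrideca-1,6,10-triene-3,13-diol; 25 angelic acid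
Product: 26 (3R,6E,10Z,13R)-11-(acetoxymethyl)-13-[(2R)-3,3-dimethyloxiran-2-yl]-3-hydroxy-3,7-dimethyltrideca-1,6,10-trien-13-yl (Z)-2-methylbut-2-enoate
Conditions: PPh3, DIAD, toluene, 0 °C to rt
Reagents that add atoms: none
Why: Mitsunobu esterification with SN2 inversion at C2 converts the threo epoxy alcohol into the erythro angelate (C2 R, the target configuration); the neutral conditions avoid angelate-to-tiglate isomerisation and the tertiary alcohol does not react.

Step 14
Reactants: 26 (3R,6E,10Z,13R)-11-(acetoxymethyl)-13-[(2R)-3,3-dimethyloxiran-2-yl]-3-hydroxy-3,7-dimethyltrideca-1,6,10-trien-13-yl (Z)-2-methylbut-2-enoate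
Product: 28 (13R)-20-acetoxy-2α-angeloyloxylabda-8(17),14-diene-3α,13-diol, via 3-O-TMS ether 27 (not isolated)
Conditions: Cp2TiCl2 (30 mol%), Mn, TMSCl, 2,4,6-collidine, THF, rt, slow addition of 26; then 1 M HCl, THF, 0 °C
Reagents that add atoms: none
Why: Proposed new method: a Nugent–RajanBabu/Justicia Ti(III) epoxypolyene radical bicyclisation (closest known case: catalytic Cp2TiCl cyclisation of 2,3-epoxyfarnesyl acetate to the 3β-hydroxy-8(17)-drimenyl acetate) run on a 2-acyloxy epoxide so that the C2 ester rather than the C3–OTi group chooses the fold; Ti(III) homolysis gives the C4 tertiary radical, 6-endo/6-endo chair–chair closure through the two alkenes forms C4–C5 and C9–C10 with H5α/C20β/H9α, the chair with the angelate equatorial (no syn-axial clash with the axial C4 methyl and the C10 CH2OAc) puts the C3–O bond axial (3α, anti to the axial methyl), and Ti(III) trapping of the C8 radical with β-H loss gives the 8(17)-ene, the low Ti(III) concentration of the catalytic protocol keeping the β-acetoxy C10 radical from being reduced before it cyclises.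

Step 15
Reactants: 28 (13R)-20-acetoxy-2α-angeloyloxylabda-8(17),14-diene-3α,13-diol
Product: 29 (13R)-20-acetoxy-2α-angeloyloxylabda-8(17),14-diene-3α,7α,13-triol (CNP0251485.1)
Conditions: SeO2 (0.5 equiv), t-BuOOH, CH2Cl2, 0 °C to rt
Reagents that add atoms: selenium dioxide, O=[Se]=O; tert-butyl hydroperoxide (terminal oxidant), CC(C)(C)OO
Why: Sharpless–Umbreit allylic oxidation (ene reaction at C17, then [2,3]-shift) hydroxylates C7 from the α (axial) face and restores the exocyclic alkene, as is usual for labd-8(17)-enes; the vinyl carbinol has no allylic hydrogen and the electron-poor angelate reacts much more slowly.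

**Compound list**
1 | hydroxyacetone | CC(=O)CO | starting material
2 | 1-[(tert-butyldimethylsilyl)oxy]propan-2-one | CC(=O)CO[Si](C)(C)C(C)(C)C | intermediate
3 | lithium 3-[(tert-butyldimethylsilyl)oxy]prop-1-en-2-olate | [Li+].C=C([O-])CO[Si](C)(C)C(C)(C)C | intermediate
4 | tert-butyldimethyl{[2-(trimethylsilyloxy)prop-2-en-1-yl]oxy}silane | C=C(O[Si](C)(C)C)CO[Si](C)(C)C(C)(C)C | intermediate
5 | 3-methylbut-2-enal (prenal) | CC(C)=CC=O | starting material
6 | (S)-1-[(tert-butyldimethylsilyl)oxy]-6-methyl-4-[(trichlorosilyl)oxy]hept-5-en-2-one | CC(C)=C[C@@H](O[Si](Cl)(Cl)Cl)CC(=O)CO[Si](C)(C)C(C)(C)C | intermediate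
7 | (S)-1-[(tert-butyldimethylsilyl)oxy]-4-hydroxy-6-methylhept-5-en-2-one | CC(C)=C[C@@H](O)CC(=O)CO[Si](C)(C)C(C)(C)C | intermediate
8 | (4S)-1-[(tert-butyldimethylsilyl)oxy]-4-[(2R)-3,3-dimethyloxiran-2-yl]-4-hydroxybutan-2-one | CC1(C)[C@H](O1)[C@@H](O)CC(=O)CO[Si](C)(C)C(C)(C)C | intermediate
9 | (4S)-1,4-bis[(tert-butyldimethylsilyl)oxy]-4-[(2R)-3,3-dimethyloxiran-2-yl]butan-2-one | CC1(C)[C@H](O1)[C@@H](O[Si](C)(C)C(C)(C)C)CC(=O)CO[Si](C)(C)C(C)(C)C | intermediate
10 | (S)-2-methylglycidol [(S)-(2-methyloxiran-2-yl)methanol] | OC[C@]1(C)OC1 | starting material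
11 | (R)-2-methylbut-3-ene-1,2-diol | OC[C@](C)(O)C=C | intermediate
12 | 5-chloropent-1-yne | C#CCCCCl | starting material
13 | [(E)-5-chloro-2-methylpent-1-en-1-yl]dimethylalane | C[Al](C)/C=C(\C)CCCCl | intermediate
14 | (E)-5-chloro-1-iodo-2-methylpent-1-ene | I/C=C(\C)CCCCl | intermediate
15 | (R)-9-{3-methyl-3,4-bis[(9-borabicyclo[3.3.1]nonan-9-yl)oxy]butyl}-9-borabicyclo[3.3.1]nonane | O(B1C2CCCC1CCC2)C[C@](C)(OB1C2CCCC1CCC2)CCB1C2CCCC1CCC2 | intermediate
16 | (2R,5E)-9-chloro-2,6-dimethylnon-5-ene-1,2-diol | OC[C@](C)(O)CC/C=C(\C)CCCCl | intermediate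
17 | (R)-2-[(3E)-7-chloro-4-methylhept-3-en-1-yl]-2-methyloxirane | C1O[C@]1(C)CC/C=C(\C)CCCCl | intermediate
18 | (3R,6E)-10-chloro-3,7-dimethyldeca-1,6-dien-3-ol | C=C[C@](C)(O)CC/C=C(\C)CCCCl | intermediate
19 | (3R,6E)-10-iodo-3,7-dimethyldeca-1,6-dien-3-ol | C=C[C@](C)(O)CC/C=C(\C)CCCI | intermediate
20 | [(4E,8R)-8-hydroxy-4,8-dimethyldeca-4,9-dien-1-yl]triphenylphosphonium iodide | C=C[C@](C)(O)CC/C=C(\C)CCC[P+](c1ccccc1)(c1ccccc1)c1ccccc1.[I-] | intermediate
21 | potassium (3R,6E)-3,7-dimethyl-10-(triphenyl-λ5-phosphanylidene)deca-1,6-dien-3-olate | C=C[C@](C)([O-])CC/C=C(\C)CCC=P(c1ccccc1)(c1ccccc1)c1ccccc1.[K+] | intermediate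
22 | (3R,6E,10Z,13S)-13-[(tert-butyldimethylsilyl)oxy]-11-{[(tert-butyldimethylsilyl)oxy]methyl}-13-[(2R)-3,3-dimethyloxiran-2-yl]-3,7-dimethyltrideca-1,6,10-trien-3-ol | CC1(C)[C@H](O1)[C@@H](O[Si](C)(C)C(C)(C)C)C/C(CO[Si](C)(C)C(C)(C)C)=C/CC/C(C)=C/CC[C@@](C)(O)C=C | intermediate
23 | (3R,6E,10Z,13S)-13-[(2R)-3,3-dimethyloxiran-2-yl]-11-(hydroxymethyl)-3,7-dimethyltrideca-1,6,10-triene-3,13-diol | CC1(C)[C@H](O1)[C@@H](O)C/C(CO)=C/CC/C(C)=C/CC[C@@](C)(O)C=C | intermediate
24 | (3R,6E,10Z,13S)-11-(acetoxymethyl)-13-[(2R)-3,3-dimethyloxiran-2-yl]-3,7-dimethyltrideca-1,6,10-triene-3,13-diol | CC1(C)[C@H](O1)[C@@H](O)C/C(COC(C)=O)=C/CC/C(C)=C/CC[C@@](C)(O)C=C | intermediate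
25 | angelic acid [(Z)-2-methylbut-2-enoic acid] | C/C=C(/C)C(=O)O | starting material
26 | (3R,6E,10Z,13R)-11-(acetoxymethyl)-13-[(2R)-3,3-dimethyloxiran-2-yl]-3-hydroxy-3,7-dimethyltrideca-1,6,10-trien-13-yl (Z)-2-methylbut-2-enoate | CC1(C)[C@H](O1)[C@H](OC(=O)/C(C)=C\C)C/C(COC(C)=O)=C/CC/C(C)=C/CC[C@@](C)(O)C=C | intermediate
27 | (13R)-20-acetoxy-2α-angeloyloxy-3α-(trimethylsilyloxy)labda-8(17),14-dien-13-ol | C=C[C@](C)(O)CC[C@H]1C(=C)CC[C@H]2C(C)(C)[C@H](O[Si](C)(C)C)[C@H](OC(=O)/C(C)=C\C)C[C@]12COC(C)=O | intermediate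
28 | (13R)-20-acetoxy-2α-angeloyloxylabda-8(17),14-diene-3α,13-diol | C=C[C@](C)(O)CC[C@H]1C(=C)CC[C@H]2C(C)(C)[C@H](O)[C@H](OC(=O)/C(C)=C\C)C[C@]12COC(C)=O | intermediate
29 | (13R)-20-acetoxy-2α-angeloyloxylabda-8(17),14-diene-3α,7α,13-triol (CNP0251485.1) | C=C[C@](C)(O)CC[C@H]1C(=C)[C@H](O)C[C@H]2C(C)(C)[C@H](O)[C@H](OC(=O)/C(C)=C\C)C[C@]12COC(C)=O | target

**Totals**
Total step count: 15.
Longest linear sequence: 10 steps (steps 1–5, then 11–15). The other branch (steps 6, 8, 9, 10, then 11–15) is 9 steps; step 7 feeds step 8.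

**Steps most likely to fail, with fallbacks**

(1) Step 14, the Ti(III) cascade. Two failure modes are real. The usual preference for an equatorial C3–OTi group may outweigh the C2 ester and give the antipodal decalin core with an axial angelate. The β-acetoxy C10 radical may also be reduced and lose acetate before ring B closes. My estimate is only a modest preference for the desired fold, so this is the main gamble of the route.

The fallback uses the stereochemically matched series and inverts C3 afterwards; it sets out from 4 and 5 and comes back at 28. The aldol of step 3 is run with the (R,R)-catalyst and gives, through the (R)-trichlorosilyl aldolate F1, the (R)-aldol F2. mCPBA as in step 4 gives the mirror-image threo epoxy alcohol F3, and TBSCl gives the bis-silyl ketone F4. Wittig reaction with ylide 21 gives the bis-silyl triene F5 and, after TBAF/AcOH, the triol F6; AcCl/collidine gives the primary acetate F7. This is esterified with retention (25, 2,4,6-trichlorobenzoyl chloride, Et3N, toluene, 80 °C) to the threo angelate F8, the C3 epimer of 26. In F8 the ester and the C3–OTi group are both equatorial in the same chair, so the cascade under the step 14 conditions should give, through the 3β-O-TMS ether F9, the 3β-alcohol F10 with the normal labdane core. Dess–Martin periodinane gives the 3-ketone F11, and K-Selectride (THF, −78 °C; equatorial attack on the 4,4-dimethyl-3-ketone) gives the axial 3α-alcohol 28.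

(2) Step 11, the Wittig union. Ketone 9 is hindered, enolisable and β-oxygenated, and Still's Z-selectivity has not been shown with so large a second substituent.

The fallback is a two-stage Horner–Wittig reaction with separation of diastereomers; it sets out from 18 and 9 and comes back at 22. Chloride 18 is P-alkylated with Ph2P(O)H/NaH (NaI cat., DMF, 50 °C) to the phosphine oxide F12. n-BuLi (2 equiv, THF, −78 °C) gives the dilithio derivative F13, which adds to ketone 9. The β-hydroxy phosphine oxides are separated on silica, and the isomer that leads to the Z-alkene, the adduct F14, is warmed with NaH in DMF. Stereospecific syn-elimination of diphenylphosphinate gives 22, which is desilylated as in the second stage of step 11.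

(3) Step 9, the one-pot epoxide formation and ylide homologation. The excess sulfonium ylide can attack the primary chloride, and the telescoped sequence is unproven on this substrate.

The fallback builds the vinyl group by carbonyl olefination; it sets out from 16 and comes back at 18. Diol 16 is oxidised (SO3·pyridine, DMSO, i-Pr2NEt, 0 °C) to the α-hydroxy aldehyde F15, and methylenation with Ph3P=CH2 (Ph3PCH3Br, KOt-Bu, THF, 0 °C; one extra equivalent for the free OH) gives 18.

Further compounds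
F1 | step 14 | (R)-1-[(tert-butyldimethylsilyl)oxy]-6-methyl-4-[(trichlorosilyl)oxy]hept-5-en-2-one | CC(C)=C[C@H](O[Si](Cl)(Cl)Cl)CC(=O)CO[Si](C)(C)C(C)(C)C
F2 | step 14 | (R)-1-[(tert-butyldimethylsilyl)oxy]-4-hydroxy-6-methylhept-5-en-2-one | CC(C)=C[C@H](O)CC(=O)CO[Si](C)(C)C(C)(C)C
F3 | step 14 | (4R)-1-[(tert-butyldimethylsilyl)oxy]-4-[(2S)-3,3-dimethyloxiran-2-yl]-4-hydroxybutan-2-one | CC1(C)[C@@H](O1)[C@H](O)CC(=O)CO[Si](C)(C)C(C)(C)C
F4 | step 14 | (4R)-1,4-bis[(tert-butyldimethylsilyl)oxy]-4-[(2S)-3,3-dimethyloxiran-2-yl]butan-2-one | CC1(C)[C@@H](O1)[C@H](O[Si](C)(C)C(C)(C)C)CC(=O)CO[Si](C)(C)C(C)(C)C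
F5 | step 14 | (3R,6E,10Z,13R)-13-[(tert-butyldimethylsilyl)oxy]-11-{[(tert-butyldimethylsilyl)oxy]methyl}-13-[(2S)-3,3-dimethyloxiran-2-yl]-3,7-dimethyltrideca-1,6,10-trien-3-ol | CC1(C)[C@@H](O1)[C@H](O[Si](C)(C)C(C)(C)C)C/C(CO[Si](C)(C)C(C)(C)C)=C/CC/C(C)=C/CC[C@@](C)(O)C=C
F6 | step 14 | (3R,6E,10Z,13R)-13-[(2S)-3,3-dimethyloxiran-2-yl]-11-(hydroxymethyl)-3,7-dimethyltrideca-1,6,10-triene-3,13-diol | CC1(C)[C@@H](O1)[C@H](O)C/C(CO)=C/CC/C(C)=C/CC[C@@](C)(O)C=C
F7 | step 14 | (3R,6E,10Z,13R)-11-(acetoxymethyl)-13-[(2S)-3,3-dimethyloxiran-2-yl]-3,7-dimethyltrideca-1,6,10-triene-3,13-diol | CC1(C)[C@@H](O1)[C@H](O)C/C(COC(C)=O)=C/CC/C(C)=C/CC[C@@](C)(O)C=C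
F8 | step 14 | (3R,6E,10Z,13R)-11-(acetoxymethyl)-13-[(2S)-3,3-dimethyloxiran-2-yl]-3-hydroxy-3,7-dimethyltrideca-1,6,10-trien-13-yl (Z)-2-methylbut-2-enoate | CC1(C)[C@@H](O1)[C@H](OC(=O)/C(C)=C\C)C/C(COC(C)=O)=C/CC/C(C)=C/CC[C@@](C)(O)C=C
F9 | step 14 | (13R)-20-acetoxy-2α-angeloyloxy-3β-(trimethylsilyloxy)labda-8(17),14-dien-13-ol | C=C[C@](C)(O)CC[C@H]1C(=C)CC[C@H]2C(C)(C)[C@@H](O[Si](C)(C)C)[C@H](OC(=O)/C(C)=C\C)C[C@]12COC(C)=O
F10 | step 14 | (13R)-20-acetoxy-2α-angeloyloxylabda-8(17),14-diene-3β,13-diol | C=C[C@](C)(O)CC[C@H]1C(=C)CC[C@H]2C(C)(C)[C@@H](O)[C@H](OC(=O)/C(C)=C\C)C[C@]12COC(C)=O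
F11 | step 14 | (13R)-20-acetoxy-2α-angeloyloxy-13-hydroxylabda-8(17),14-dien-3-one | C=C[C@](C)(O)CC[C@H]1C(=C)CC[C@H]2C(C)(C)C(=O)[C@H](OC(=O)/C(C)=C\C)C[C@]12COC(C)=O
F12 | step 11 | [(4E,8R)-8-hydroxy-4,8-dimethyldeca-4,9-dien-1-yl]diphenylphosphine oxide | C=C[C@](C)(O)CC/C=C(\C)CCCP(=O)(c1ccccc1)c1ccccc1
F13 | step 11 | dilithium salt of F12 (alkoxide and α-phosphinoyl carbanion) | [Li+].[Li+].C=C[C@](C)([O-])CC/C=C(\C)CC[CH-]P(=O)(c1ccccc1)c1ccccc1
F14 | step 11 | β-hydroxy phosphine oxide adduct of F13 and 9 (the C5/C10 diastereomer whose syn-elimination gives the Z-alkene) | CC1(C)[C@H](O1)[C@@H](O[Si](C)(C)C(C)(C)C)C[C@](O)(CO[Si](C)(C)C(C)(C)C)[C@H](P(=O)(c1ccccc1)c1ccccc1)CC/C(C)=C/CC[C@@](C)(O)C=C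
F15 | step 9 | (2R,5E)-9-chloro-2-hydroxy-2,6-dimethylnon-5-enal | O=C[C@](C)(O)CC/C=C(\C)CCCCl
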